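The target is cut at the furanone C3–vinyl bond (final Stille coupling) and at the exocyclic furanone C5=CH bond (vinylogous aldol condensation), so that both six-membered rings descend from one enol triflate of (4R,6R)-actinol. The triol ring (C1 gem-dimethyl, C3 secondary carbinol, C5 methyl carbinol, C6 side-chain carbinol) is completed in one flask from the ethynylcyclohexenol: the C3 hydroxyl, homoallylic to the ring C5=C6 alkene, steers vanadium-catalysed epoxidation to its own face, and water then opens the oxirane at C5 with inversion. This forms the C5–O and C6–O bonds and both tertiary stereocentres. The precursor is the free (R)-enynol bearing a terminal alkyne.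

Key step: step 5

Remark: ring positions C1, C3, C5 and C6 in the steps follow the numbering of the overview for both six-membered rings; LDA is taken as a commercial solution, and all polyenes are handled under argon in dim light.

Step 1
Reactants: 1 (4R,6R)-actinol
Product: 2 (4R,6R)-4-[(tert-butyldimethylsilyl)oxy]-2,2,6-trimethylcyclohexan-1-one
Conditions: TBSCl, imidazole, DMF, rt
Reagents that add atoms: tert-butyldimethylsilyl chloride, CC(C)(C)[Si](C)(C)Cl
Why: Silyl ether formation on the unhindered secondary alcohol masks the hydroxyl for the enolisation that follows and touches neither stereocentre.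

Step 2
Reactants: 2 silylated actinol
Product: 3 (4R)-4-[(tert-butyldimethylsilyl)oxy]-2,6,6-trimethylcyclohex-1-en-1-yl trifluoromethanesulfonate
Conditions: LDA, THF, −78 °C; then PhNTf2, −78 °C → rt
Reagents that add atoms: N-phenylbis(trifluoromethanesulfonimide), O=S(=O)(N(c1ccccc1)S(=O)(=O)C(F)(F)F)C(F)(F)F
Why: The ketone can enolise only toward the methyl-bearing carbon because the other α-carbon is quaternary, so enolate O-triflation (enol triflate formation) should give a single tetrasubstituted alkenyl triflate, the methyl-bearing stereocentre being erased on purpose.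

Step 3
Reactants: 3 enol triflate; 4 ethynyltrimethylsilane
Product: 5 tert-butyldimethyl{[(1R)-3,5,5-trimethyl-4-[(trimethylsilyl)ethynyl]cyclohex-3-en-1-yl]oxy}silane
Conditions: Pd(PPh3)4 (cat.), CuI (cat.), Et3N, DMF, rt → 50 °C
Reagents that add atoms: none
Why: Sonogashira coupling of an alkenyl triflate with a terminal alkyne works even at a fully substituted, neopentyl-flanked sp2 carbon and installs both alkyne carbons with the ring alkene already fixed in place.

Step 4
Reactants: 5 bis-silylated enyne
Product: 6 (1R)-4-ethynyl-3,5,5-trimethylcyclohex-3-en-1-ol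
Conditions: TBAF, THF, 0 °C → rt
Reagents that add atoms: none
Why: Fluoride-mediated desilylation cleaves the C(sp)–Si bond and the silyl ether in one operation, releasing the terminal alkyne and the free carbinol that the next step needs as its directing group.

Step 5
Reactants: 6 ethynyl cyclohexenol
Product: 8 (1S,2R,4S)-1-ethynyl-2,6,6-trimethylcyclohexane-1,2,4-triol, via syn-epoxy alcohol 7 (not isolated)
Conditions: VO(acac)2 (cat.), t-BuOOH (in decane), CH2Cl2, 0 °C → rt; then THF–H2O, HClO4 (cat.), 0 °C → rt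
Reagents that add atoms: tert-butyl hydroperoxide, CC(C)(C)OO; water, O
Why: The C3 hydroxyl binds vanadium(V) as an alkoxide beside the coordinated tert-butyl peroxide and, from a pseudo-axial position, passes oxygen to the C5=C6 alkene on its own face (hydroxyl-directed vanadium epoxidation of a homoallylic cyclohexenol), giving syn-epoxide 7. Added aqueous acid protonates the oxirane and water attacks C5 anti to the breaking C5–O bond through a chair-like transition state (acid-catalysed trans-diaxial epoxide hydrolysis, Fürst–Plattner rule), so the closest known reaction types are these two, run in sequence in one flask. No ring of the product is closed; the oxirane is a transient three-membered ring formed by concerted oxygen transfer and opened again. The C6 stereocentre is set by the C3 hydroxyl through metal delivery and keeps its oxygen, and the C5 stereocentre is set by inversion in the anti opening, so both are relayed from C3. The step needs face selectivity, which the directing C3–OH secures, and site selectivity, which is secured because opening at C5 leads to the chair with C3–OH, C5–Me and the ethynyl group equatorial whereas opening at C6 would force three syn-axial substituents, and because the terminal ethynyl group inductively disfavours positive charge at the neopentyl C6. The alkyne is inert to both reagents and offers no path to a furanoid ether, and the cis C3–OH cannot reach the rear of either oxirane carbon.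

Step 6
Reactants: 8 ethynyl triol
Product: 9 (1R,2R,4S)-2,6,6-trimethyl-1-[(E)-2-(tributylstannyl)ethenyl]cyclohexane-1,2,4-triol
Conditions: Bu3SnH, PdCl2(PPh3)2 (cat.), THF, 0 °C → rt
Reagents that add atoms: tributyltin hydride, CCCC[SnH](CCCC)CCCC
Why: Palladium-catalysed hydrostannation is a syn addition that places tin on the terminal carbon of an alkyne flanked by a fully substituted carbinol, so the E-β-stannyl alkene should form with the three hydroxyls left free.

Step 7
Reactants: 3 enol triflate; 10 (E)-3-methylpent-2-en-4-yn-1-ol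
Product: 11 (E)-5-[(4R)-4-[(tert-butyldimethylsilyl)oxy]-2,6,6-trimethylcyclohex-1-en-1-yl]-3-methylpent-2-en-4-yn-1-ol
Conditions: Pd(PPh3)4 (cat.), CuI (cat.), Et3N, DMF, rt
Reagents that add atoms: none
Why: Sonogashira coupling of the same triflate with the commercial E-enynol joins ring and chain at the alkyne, and the E-trisubstituted alkene is brought in ready-made instead of being constructed.

Step 8
Reactants: 11 enynol
Product: 12 (E)-5-[(4R)-4-[(tert-butyldimethylsilyl)oxy]-2,6,6-trimethylcyclohex-1-en-1-yl]-3-methylpent-2-en-4-ynal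
Conditions: MnO2, CH2Cl2, rt
Reagents that add atoms: none
Why: Manganese dioxide oxidises only the allylic primary alcohol (allylic alcohol oxidation) and leaves the silyl ether and the enyne untouched.

Step 9
Reactants: 12 enynal; 13 triethyl 4-phosphonocrotonate
Product: 14 ethyl (2E,4E,6E)-9-[(4R)-4-[(tert-butyldimethylsilyl)oxy]-2,6,6-trimethylcyclohex-1-en-1-yl]-7-methylnona-2,4,6-trien-8-ynoate
Conditions: 13, LiHMDS, THF, −78 °C; then 12, −78 → 0 °C
Reagents that add atoms: none
Why: Horner–Wadsworth–Emmons olefination with the vinylogous phosphonate adds four carbons and should form the new disubstituted alkene with the E selectivity typical of stabilised phosphonate anions, the crotonate alkene staying E.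

Step 10
Reactants: 14 trienynoate
Product: 15 (2E,4E,6E)-9-[(4R)-4-[(tert-butyldimethylsilyl)oxy]-2,6,6-trimethylcyclohex-1-en-1-yl]-7-methylnona-2,4,6-trien-8-yn-1-ol
Conditions: DIBAL-H, CH2Cl2, −78 °C; Rochelle salt work-up
Reagents that add atoms: none
Why: DIBAL-H reduces the conjugated ester to the allylic alcohol by 1,2-hydride delivery at low temperature (ester reduction) without touching the polyene, the alkyne or the silyl ether.

Step 11
Reactants: 15 trienynol
Product: 16 (2E,4E,6E)-9-[(4R)-4-[(tert-butyldimethylsilyl)oxy]-2,6,6-trimethylcyclohex-1-en-1-yl]-7-methylnona-2,4,6-trien-8-ynal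
Conditions: MnO2, CH2Cl2, rt
Reagents that add atoms: none
Why: Allylic alcohol oxidation with manganese dioxide gives the polyenal under neutral conditions that should preserve the E geometries.

Step 12
Reactants: 16 trienynal; 17 2-(triphenylphosphoranylidene)propanal
Product: 18 (2E,4E,6E,8E)-11-[(4R)-4-[(tert-butyldimethylsilyl)oxy]-2,6,6-trimethylcyclohex-1-en-1-yl]-2,9-dimethylundeca-2,4,6,8-tetraen-10-ynal
Conditions: toluene, 90 °C
Reagents that add atoms: none
Why: Wittig olefination with the stabilised formyl ylide should give the α-methyl enal with E geometry, and the product, being a more hindered and less electrophilic aldehyde, should not react a second time.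

Step 13
Reactants: 18 chain aldehyde; 19 3-bromofuran-2(5H)-one
Product: 22 (5Z)-3-bromo-5-[(2E,4E,6E,8E)-11-[(4R)-4-[(tert-butyldimethylsilyl)oxy]-2,6,6-trimethylcyclohex-1-en-1-yl]-2,9-dimethylundeca-2,4,6,8-tetraen-10-yn-1-ylidene]furan-2(5H)-one, via bromo silyloxyfuran 20 (not isolated), via silylated aldol adduct 21 (not isolated)
Conditions: TBSOTf, i-Pr2NEt, CH2Cl2, −78 °C → rt; then DBU, rt
Reagents that add atoms: none
Why: The 2-silyloxyfuran formed in the flask adds through its γ-carbon to the aldehyde carbonyl (vinylogous Mukaiyama aldol addition) and DBU then induces E1cB loss of silanol (vinylogous aldol condensation), the Z ylidene geometry being the thermodynamically preferred one reached through the reversible furanolate.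

Step 14
Reactants: 22 silylated bromo ylidenebutenolide
Product: 23 (5Z)-3-bromo-5-[(2E,4E,6E,8E)-11-[(4R)-4-hydroxy-2,6,6-trimethylcyclohex-1-en-1-yl]-2,9-dimethylundeca-2,4,6,8-tetraen-10-yn-1-ylidene]furan-2(5H)-one
Conditions: HF·pyridine, pyridine, THF, 0 °C → rt
Reagents that add atoms: none
Why: Buffered HF·pyridine removes the secondary silyl ether (desilylation) under non-basic conditions that the bromobutenolide and the polyene should tolerate.

Step 15
Reactants: 23 bromo ylidenebutenolide; 9 vinylstannane triol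
Product: 24 (5Z)-5-[(2E,4E,6E,8E)-11-[(4R)-4-hydroxy-2,6,6-trimethylcyclohex-1-en-1-yl]-2,9-dimethylundeca-2,4,6,8-tetraen-10-yn-1-ylidene]-3-[(E)-2-[(1R,2R,4S)-1,2,4-trihydroxy-2,6,6-trimethylcyclohexyl]ethenyl]furan-2(5H)-one (target, CNP0163979.1)
Conditions: Pd2(dba)3 (cat.), AsPh3, NMP, rt → 40 °C, dark
Reagents that add atoms: none
Why: Stille coupling of an α-bromo ylidenebutenolide with an E-alkenylstannane proceeds with retention at both sp2 carbons under neutral conditions, so the four free hydroxyls, the lactone and all alkene geometries should survive and the vinyl E geometry is carried over from 9.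

Compound list
1 | (4R,6R)-actinol, (4R,6R)-4-hydroxy-2,2,6-trimethylcyclohexan-1-one | O=C1C(C)(C)C[C@H](O)C[C@H]1C | starting material
2 | (4R,6R)-4-[(tert-butyldimethylsilyl)oxy]-2,2,6-trimethylcyclohexan-1-one | O=C1C(C)(C)C[C@H](O[Si](C)(C)C(C)(C)C)C[C@H]1C | intermediate
3 | (4R)-4-[(tert-butyldimethylsilyl)oxy]-2,6,6-trimethylcyclohex-1-en-1-yl trifluoromethanesulfonate | CC1=C(OS(=O)(=O)C(F)(F)F)C(C)(C)C[C@H](O[Si](C)(C)C(C)(C)C)C1 | intermediate
4 | ethynyltrimethylsilane | C[Si](C)(C)C#C | starting material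
5 | tert-butyldimethyl{[(1R)-3,5,5-trimethyl-4-[(trimethylsilyl)ethynyl]cyclohex-3-en-1-yl]oxy}silane | CC1=C(C#C[Si](C)(C)C)C(C)(C)C[C@H](O[Si](C)(C)C(C)(C)C)C1 | intermediate
6 | (1R)-4-ethynyl-3,5,5-trimethylcyclohex-3-en-1-ol (ethynyl cyclohexenol, key-step precursor) | CC1=C(C#C)C(C)(C)C[C@H](O)C1 | intermediate
7 | (1S,4S,6S)-1-ethynyl-2,2,6-trimethyl-7-oxabicyclo[4.1.0]heptan-4-ol (oxirane oxygen cis to the hydroxyl) | C#C[C@]12O[C@@]1(C)C[C@@H](O)CC2(C)C | intermediate
8 | (1S,2R,4S)-1-ethynyl-2,6,6-trimethylcyclohexane-1,2,4-triol (1-OH and 4-OH cis, 2-OH trans to both; key-step product) | C#C[C@@]1(O)C(C)(C)C[C@H](O)C[C@@]1(C)O | intermediate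
9 | (1R,2R,4S)-2,6,6-trimethyl-1-[(E)-2-(tributylstannyl)ethenyl]cyclohexane-1,2,4-triol | CCCC[Sn](CCCC)(CCCC)/C=C/[C@@]1(O)C(C)(C)C[C@H](O)C[C@@]1(C)O | intermediate
10 | (E)-3-methylpent-2-en-4-yn-1-ol | C#C/C(C)=C/CO | starting material
11 | (E)-5-[(4R)-4-[(tert-butyldimethylsilyl)oxy]-2,6,6-trimethylcyclohex-1-en-1-yl]-3-methylpent-2-en-4-yn-1-ol | CC1=C(C#C/C(C)=C/CO)C(C)(C)C[C@H](O[Si](C)(C)C(C)(C)C)C1 | intermediate
12 | (E)-5-[(4R)-4-[(tert-butyldimethylsilyl)oxy]-2,6,6-trimethylcyclohex-1-en-1-yl]-3-methylpent-2-en-4-ynal | CC1=C(C#C/C(C)=C/C=O)C(C)(C)C[C@H](O[Si](C)(C)C(C)(C)C)C1 | intermediate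
13 | triethyl 4-phosphonocrotonate, ethyl (E)-4-(diethoxyphosphoryl)but-2-enoate | CCOC(=O)/C=C/CP(=O)(OCC)OCC | starting material
14 | ethyl (2E,4E,6E)-9-[(4R)-4-[(tert-butyldimethylsilyl)oxy]-2,6,6-trimethylcyclohex-1-en-1-yl]-7-methylnona-2,4,6-trien-8-ynoate | CC1=C(C#C/C(C)=C/C=C/C=C/C(=O)OCC)C(C)(C)C[C@H](O[Si](C)(C)C(C)(C)C)C1 | intermediate
15 | (2E,4E,6E)-9-[(4R)-4-[(tert-butyldimethylsilyl)oxy]-2,6,6-trimethylcyclohex-1-en-1-yl]-7-methylnona-2,4,6-trien-8-yn-1-ol | CC1=C(C#C/C(C)=C/C=C/C=C/CO)C(C)(C)C[C@H](O[Si](C)(C)C(C)(C)C)C1 | intermediate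
16 | (2E,4E,6E)-9-[(4R)-4-[(tert-butyldimethylsilyl)oxy]-2,6,6-trimethylcyclohex-1-en-1-yl]-7-methylnona-2,4,6-trien-8-ynal | CC1=C(C#C/C(C)=C/C=C/C=C/C=O)C(C)(C)C[C@H](O[Si](C)(C)C(C)(C)C)C1 | intermediate
17 | 2-(triphenylphosphoranylidene)propanal | CC(C=O)=P(c1ccccc1)(c1ccccc1)c1ccccc1 | starting material
18 | (2E,4E,6E,8E)-11-[(4R)-4-[(tert-butyldimethylsilyl)oxy]-2,6,6-trimethylcyclohex-1-en-1-yl]-2,9-dimethylundeca-2,4,6,8-tetraen-10-ynal (chain aldehyde) | CC1=C(C#C/C(C)=C/C=C/C=C/C=C(C)/C=O)C(C)(C)C[C@H](O[Si](C)(C)C(C)(C)C)C1 | intermediate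
19 | 3-bromofuran-2(5H)-one | O=C1OCC=C1Br | starting material
20 | [(3-bromofuran-2-yl)oxy](tert-butyl)dimethylsilane | CC(C)(C)[Si](C)(C)Oc1occc1Br | intermediate
21 | 3-bromo-5-[(2E,4E,6E,8E)-1-[(tert-butyldimethylsilyl)oxy]-11-[(4R)-4-[(tert-butyldimethylsilyl)oxy]-2,6,6-trimethylcyclohex-1-en-1-yl]-2,9-dimethylundeca-2,4,6,8-tetraen-10-yn-1-yl]furan-2(5H)-one (diastereomer mixture at the two new carbons, both removed in the elimination) | CC1=C(C#C/C(C)=C/C=C/C=C/C=C(C)/C(O[Si](C)(C)C(C)(C)C)C2OC(=O)C(Br)=C2)C(C)(C)C[C@H](O[Si](C)(C)C(C)(C)C)C1 | intermediate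
22 | (5Z)-3-bromo-5-[(2E,4E,6E,8E)-11-[(4R)-4-[(tert-butyldimethylsilyl)oxy]-2,6,6-trimethylcyclohex-1-en-1-yl]-2,9-dimethylundeca-2,4,6,8-tetraen-10-yn-1-ylidene]furan-2(5H)-one | CC1=C(C#C/C(C)=C/C=C/C=C/C=C(C)/C=C2C=C(Br)C(=O)O/2)C(C)(C)C[C@H](O[Si](C)(C)C(C)(C)C)C1 | intermediate
23 | (5Z)-3-bromo-5-[(2E,4E,6E,8E)-11-[(4R)-4-hydroxy-2,6,6-trimethylcyclohex-1-en-1-yl]-2,9-dimethylundeca-2,4,6,8-tetraen-10-yn-1-ylidene]furan-2(5H)-one | CC1=C(C#C/C(C)=C/C=C/C=C/C=C(C)/C=C2C=C(Br)C(=O)O/2)C(C)(C)C[C@H](O)C1 | intermediate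
24 | (5Z)-5-[(2E,4E,6E,8E)-11-[(4R)-4-hydroxy-2,6,6-trimethylcyclohex-1-en-1-yl]-2,9-dimethylundeca-2,4,6,8-tetraen-10-yn-1-ylidene]-3-[(E)-2-[(1R,2R,4S)-1,2,4-trihydroxy-2,6,6-trimethylcyclohexyl]ethenyl]furan-2(5H)-one | CC1=C(C#C/C(C)=C/C=C/C=C/C=C(C)/C=C2C=C(/C=C/[C@@]3(O)C(C)(C)C[C@H](O)C[C@@]3(C)O)C(=O)O/2)C(C)(C)C[C@H](O)C1 | target

Total step count: 15.
Longest linear sequence: 11 steps (1, 2, 7 to 15). The triol branch (steps 3 to 6) joins at step 15.

Steps most likely to fail

1. Step 5 (key step).
- Process at risk: oxygen transfer from the vanadium alkoxide to the hindered, alkyne-conjugated tetrasubstituted alkene may be slow enough for undirected oxidation to compete, which erodes face selectivity. In the acidic stage the protonated oxirane may rearrange by ring contraction or a 1,2-shift, or be attacked at C6 instead of C5.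
- Fallback (sets out from 5, returns at 8): the face is set by the reagent instead of the substrate. Dioxirane epoxidation of 5 with a fructose-derived chiral ketone and Oxone (Shi epoxidation, known for conjugated enynes) would be used, with the ketone enantiomer whose spiro transition state addresses the face cis to the silyloxy group. This should give the silylated syn-epoxide F1. Separate hydrolysis with dilute aqueous HClO4 in THF should then give the silylated diol F2 by the same anti opening at C5. TBAF would remove both silyl groups and deliver 8.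

2. Step 13.
- Process at risk: the amine bases may add to or degrade the brominated butenolide, or the silyloxyfuran may add to the tetraenal in a conjugate sense, before γ-aldol addition and elimination are complete.
- Fallback (sets out from 18, returns at 22): the butenolide is built by alkyne lactonisation instead of aldol condensation. One-carbon homologation of 18 with lithiated trimethylsilyldiazomethane (Colvin rearrangement) would give the terminal diyne F3. Sonogashira coupling at the β-bromine of methyl (E)-2,3-dibromopropenoate F4 (from methyl propiolate and bromine) would give the bromo enynoate F5. Saponification with LiOH would give the bromo enynoic acid F6. Silver(I)-catalysed 5-exo-dig lactonisation, an anti addition of the carboxylate across the alkyne, would close the Z-ylidene bromobutenolide 22.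

3. Step 15.
- Process at risk: transmetalation of the hindered β-stannylvinyl carbinol may be slow, so that protodestannylation, stannane homocoupling or palladium-induced E/Z scrambling of the polyenyl bromobutenolide compete.
- Fallback (sets out from 8, returns at 24): boron replaces tin. Copper-catalysed borylation of the terminal alkyne of 8 (B2pin2, CuCl, phosphine, NaOt-Bu, MeOH) would give the (E)-vinylboronate F7. Suzuki–Miyaura coupling of F7 with 23 (Pd(PPh3)4, K3PO4, THF–H2O, rt) would give 24.

Further compounds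
F1 | step 5 | tert-butyldimethyl{[(1S,4S,6S)-2,2,6-trimethyl-1-[(trimethylsilyl)ethynyl]-7-oxabicyclo[4.1.0]heptan-4-yl]oxy}silane | C[Si](C)(C)C#C[C@]12O[C@@]1(C)C[C@@H](O[Si](C)(C)C(C)(C)C)CC2(C)C
F2 | step 5 | (1S,2R,4S)-4-[(tert-butyldimethylsilyl)oxy]-2,6,6-trimethyl-1-[(trimethylsilyl)ethynyl]cyclohexane-1,2-diol | C[Si](C)(C)C#C[C@@]1(O)C(C)(C)C[C@H](O[Si](C)(C)C(C)(C)C)C[C@@]1(C)O
F3 | step 13 | tert-butyl{[(1R)-4-[(3E,5E,7E,9E)-3,10-dimethyldodeca-3,5,7,9-tetraene-1,11-diyn-1-yl]-3,5,5-trimethylcyclohex-3-en-1-yl]oxy}dimethylsilane | CC1=C(C#C/C(C)=C/C=C/C=C/C=C(C)/C#C)C(C)(C)C[C@H](O[Si](C)(C)C(C)(C)C)C1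
F4 | step 13 | methyl (E)-2,3-dibromoprop-2-enoate | COC(=O)/C(Br)=C\Br
F5 | step 13 | methyl (2E,6E,8E,10E,12E)-2-bromo-15-[(4R)-4-[(tert-butyldimethylsilyl)oxy]-2,6,6-trimethylcyclohex-1-en-1-yl]-6,13-dimethylpentadeca-2,6,8,10,12-pentaene-4,14-diynoate | CC1=C(C#C/C(C)=C/C=C/C=C/C=C(C)/C#C/C=C(Br)\C(=O)OC)C(C)(C)C[C@H](O[Si](C)(C)C(C)(C)C)C1
F6 | step 13 | (2E,6E,8E,10E,12E)-2-bromo-15-[(4R)-4-[(tert-butyldimethylsilyl)oxy]-2,6,6-trimethylcyclohex-1-en-1-yl]-6,13-dimethylpentadeca-2,6,8,10,12-pentaene-4,14-diynoic acid | CC1=C(C#C/C(C)=C/C=C/C=C/C=C(C)/C#C/C=C(Br)\C(=O)O)C(C)(C)C[C@H](O[Si](C)(C)C(C)(C)C)C1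
F7 | step 15 | (1R,2R,4S)-2,6,6-trimethyl-1-[(E)-2-(4,4,5,5-tetramethyl-1,3,2-dioxaborolan-2-yl)ethenyl]cyclohexane-1,2,4-triol | CC1(C)OB(/C=C/[C@@]2(O)C(C)(C)C[C@H](O)C[C@@]2(C)O)OC1(C)C
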